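**Retrosynthetic overview**

1. C40 = C10 + C20 + C10. The C7=C8 alkene is cut last: Julia–Kocienski olefination of ring sulfone 18 with C30 polyenal 23. Polyenal 23 comes from commercial crocetin dialdehyde 22 and benzylic phosphonate 21 by a mono Horner–Wadsworth–Emmons reaction.
2. Sulfone 18 comes from acid 14 by reduction, Mitsunobu thioetherification and S-oxidation, so that C6 is never alpha to an aldehyde.
3. Ring order: the arene is bought as 1,2,3-trimethylbenzene. The cyclohexadiene is the only ring made (step 6). Its C5–C6 bond is closed by an Ireland–Claisen ring contraction of the silyl ketene acetal of 6-allenyl δ-lactone 11, a temporary ring made in step 5. This one operation gives the carbocycle, the C6 stereocentre, the cis C3=C4 alkene and the C5=C18 methylidene.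
4. Enabling feature: ring carbon C6 carries an exocyclic carbon C7 that can be a carboxyl. The ring alkene C3=C4 is then γ,δ to it, and C5 between them bears =CH2. This 2-substituted 1,3-diene (C18=C5–C4=C3) beside a carboxyl-bearing carbon is the retron of a [3,3] shift onto the central carbon of an allene, with the ring O–C3 bond as the bond that breaks.
5. Lactone 11: 3,3-dimethylglutaric anhydride, half ester, silyl ynone, (R)-propargylic alcohol (asymmetric transfer hydrogenation), allene (Crabbé homologation), lactonisation.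

Key step: step 6

Remark: carotenoid numbering is used for the end group (C1 = CMe2, C2 = CH2, C3=C4 = ring alkene, C5 = methylidene-bearing carbon, C18 = its CH2, C6 = stereocentre, C7 = first chain carbon); 22, 19 and the amide bases (as solutions) are assumed purchasable, and the (R,R)-catalyst of step 3 is assumed to give the (R)-carbinol as with other silyl ynones (otherwise its antipode is used).

**Route**

Step 1
Reactants: 1 3,3-dimethylglutaric anhydride
Product: 2 5-methoxy-3,3-dimethyl-5-oxopentanoic acid
Conditions: MeOH, reflux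
Reagents that add atoms: methanol, CO
Why: Methanolysis of a symmetric cyclic anhydride (nucleophilic acyl substitution) can only give the one half ester because both carbonyl groups are equivalent.

Step 2
Reactants: 2 5-methoxy-3,3-dimethyl-5-oxopentanoic acid; 3 bis(trimethylsilyl)acetylene
Product: 5 methyl 3,3-dimethyl-5-oxo-7-(trimethylsilyl)hept-6-ynoate, via acid chloride 4 (not isolated)
Conditions: (COCl)2, DMF (cat.), CH2Cl2, 0 °C to rt, evaporate; then 3, AlCl3, CH2Cl2, 0 °C
Reagents that add atoms: none
Why: The acid chloride formed by Vilsmeier-catalysed chlorination ipso-acylates one C–Si bond of the bis-silyl alkyne (Friedel–Crafts acylation of an alkynylsilane), and the remaining silyl group protects the ynone terminus.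

Step 3
Reactants: 5 methyl 3,3-dimethyl-5-oxo-7-(trimethylsilyl)hept-6-ynoate
Product: 6 methyl (5R)-5-hydroxy-3,3-dimethyl-7-(trimethylsilyl)hept-6-ynoate
Conditions: Ru[(1R,2R)-TsNCH(Ph)CH(Ph)NH](η6-p-cymene) (1 mol %), i-PrOH, rt
Reagents that add atoms: none
Why: Noyori asymmetric transfer hydrogenation of an alkynyl ketone, in which the bifunctional Ru–H/N–H catalyst distinguishes the alkynyl from the sp3 substituent and the (R,R)-ligand should deliver hydride to the face that gives the (R)-carbinol, the only stereocentre of the route that is set by a reagent.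

Step 4
Reactants: 6 methyl (5R)-5-hydroxy-3,3-dimethyl-7-(trimethylsilyl)hept-6-ynoate
Product: 7 methyl (5R)-5-hydroxy-3,3-dimethylhept-6-ynoate
Conditions: K2CO3 (0.2 equiv), MeOH, 0 °C to rt; neutral work-up
Reagents that add atoms: none
Why: Methoxide-mediated protodesilylation of the alkynylsilane leaves the carbinol centre untouched, and any lactonised material converges on 11 in step 5.

Step 5
Reactants: 7 methyl (5R)-5-hydroxy-3,3-dimethylhept-6-ynoate; 8 paraformaldehyde
Product: 11 (6R)-4,4-dimethyl-6-(propa-1,2-dien-1-yl)oxan-2-one, via propargylic amine 9 (not isolated), via allenyl hydroxy ester 10 (not isolated)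
Conditions: 8, CuI (0.5 equiv), (c-C6H11)2NH, 1,4-dioxane, reflux; then camphorsulfonic acid (cat.), CH2Cl2, rt
Reagents that add atoms: none
Why: Crabbé homologation, in which the copper-mediated Mannich condensation gives the propargylic amine and its 1,5-hydride shift with loss of imine gives the terminal allene without touching the free carbinol centre; acid then closes the δ-lactone, helped by the gem-dimethyl group.

Step 6
Reactants: 11 (6R)-4,4-dimethyl-6-(propa-1,2-dien-1-yl)oxan-2-one
Product: 14 (1S)-6,6-dimethyl-2-methylidenecyclohex-3-ene-1-carboxylic acid, via silyl ketene acetal 12 (not isolated), via silyl ester 13 (not isolated)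
Conditions: LiN(i-Pr)2, THF, −78 °C; t-BuMe2SiCl, DMPU, −78 °C to rt; PhMe, 100 °C; then AcOH/THF/H2O, rt
Reagents that add atoms: none
Why: Proposed new method: the lactone enolate is O-silylated to cyclic ketene acetal 12, whose C6=C7–O–C3–C4=C5 array undergoes a concerted [3,3] shift in which C6 bonds to the central allene carbon C5 while the ring O–C3 bond breaks, and the distal allene π bond is left as the exocyclic C5=C18 methylidene. The closest known reactions are the Ireland–Claisen carbocyclisation of 6-alkenyl δ-lactone silyl ketene acetals and the Ireland–Claisen rearrangement of acyclic α-allenic esters to 2-substituted 1,3-dienes; their combination, an allene as the migrating terminus inside a lactone, has not been shown. The six-membered carbocycle is closed by ring contraction of the oxacycle through a boat, bicyclo[2.2.2]-like transition state, the only geometry that the two-carbon tether C1–C2 allows. The new C6 stereocentre is controlled by the C3 carbinol centre alone: the allenyl group must sit axial, bonding is suprafacial on both components, and the (R)-lactone should give the (S)-acid while the C3 centre is destroyed. The step needs O- over C-silylation (t-BuMe2SiCl/DMPU on the lithium enolate), rearrangement faster than allene oligomerisation (helped by loss of cumulene strain and gain of a conjugated diene and a carboxyl C=O) and a cis ring alkene, which the ring itself enforces. The diene that forms is locked s-trans and cannot dimerise by Diels–Alder reaction, and the C6–H of the silyl ester is not enolised under the neutral thermal conditions.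

Step 7
Reactants: 14 (1S)-6,6-dimethyl-2-methylidenecyclohex-3-ene-1-carboxylic acid
Product: 15 [(1S)-6,6-dimethyl-2-methylidenecyclohex-3-en-1-yl]methanol
Conditions: LiAlH4, Et2O, 0 °C; aq. NaOH work-up
Reagents that add atoms: none
Why: Hydride reduction of a carboxylic acid goes through the carboxylate, which cannot enolise, so the C6 centre and the unconjugated diene are kept.

Step 8
Reactants: 15 [(1S)-6,6-dimethyl-2-methylidenecyclohex-3-en-1-yl]methanol
Product: 16 5-({[(1S)-6,6-dimethyl-2-methylidenecyclohex-3-en-1-yl]methyl}sulfanyl)-1-phenyl-1H-tetrazole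
Conditions: 1-phenyl-1H-tetrazole-5-thiol, PPh3, DIAD, THF, 0 °C to rt
Reagents that add atoms: 1-phenyl-1H-tetrazole-5-thiol, Sc1nnnn1-c1ccccc1
Why: Mitsunobu thioetherification, in which the acidic thiol displaces the oxyphosphonium of the primary alcohol by SN2 at C7, one carbon away from the stereocentre, under neutral conditions.

Step 9
Reactants: 16 5-({[(1S)-6,6-dimethyl-2-methylidenecyclohex-3-en-1-yl]methyl}sulfanyl)-1-phenyl-1H-tetrazole
Product: 18 5-({[(1S)-6,6-dimethyl-2-methylidenecyclohex-3-en-1-yl]methyl}sulfonyl)-1-phenyl-1H-tetrazole, via sulfoxide 17 (not isolated)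
Conditions: (NH4)6Mo7O24·4H2O (10 mol %), 30% H2O2, EtOH, 0 °C to rt
Reagents that add atoms: hydrogen peroxide, OO
Why: Molybdate-catalysed peroxide oxidation of a sulfide to the sulfone is much faster at sulfur than at an unactivated diene and is the usual entry to Julia–Kocienski sulfones.

Step 10
Reactants: 19 1,2,3-trimethylbenzene; 8 paraformaldehyde
Product: 20 1-(bromomethyl)-2,3,4-trimethylbenzene
Conditions: 8 (1 equiv), HBr (33% in AcOH), AcOH, 45 °C
Reagents that add atoms: hydrogen bromide, Br
Why: Electrophilic bromomethylation (Blanc type) should go to position 4, which is activated ortho and para by two methyl groups against one for position 5, and limiting formaldehyde restrains a second substitution.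

Step 11
Reactants: 20 1-(bromomethyl)-2,3,4-trimethylbenzene
Product: 21 diethyl [(2,3,4-trimethylphenyl)methyl]phosphonate
Conditions: P(OEt)3, neat, 130 °C
Reagents that add atoms: triethyl phosphite, CCOP(OCC)OCC
Why: Michaelis–Arbuzov reaction of a reactive benzylic bromide, driven by loss of volatile bromoethane.

Step 12
Reactants: 21 diethyl [(2,3,4-trimethylphenyl)methyl]phosphonate; 22 crocetin dialdehyde
Product: 23 (2E,4E,6E,8E,10E,12E,14E,16E)-2,6,11,15-tetramethyl-17-(2,3,4-trimethylphenyl)heptadeca-2,4,6,8,10,12,14,16-octaenal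
Conditions: KOC(CH3)3, THF, 0 °C; anion added dropwise to 22 (3 equiv), THF, 0 °C to rt, dark
Reagents that add atoms: none
Why: Horner–Wadsworth–Emmons olefination with a benzylic phosphonate gives E-styrenes, and inverse addition to excess dialdehyde favours mono-olefination while the unused 22 is recovered.

Step 13
Reactants: 18 5-({[(1S)-6,6-dimethyl-2-methylidenecyclohex-3-en-1-yl]methyl}sulfonyl)-1-phenyl-1H-tetrazole; 23 (2E,4E,6E,8E,10E,12E,14E,16E)-2,6,11,15-tetramethyl-17-(2,3,4-trimethylphenyl)heptadeca-2,4,6,8,10,12,14,16-octaenal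
Product: 24 (6S)-3,4-didehydro-γ,χ-carotene (the target)
Conditions: KN(SiMe3)2, DME, −60 °C; then 23, −60 °C to rt, dark, argon
Reagents that add atoms: none
Why: Julia–Kocienski olefination, in which the metalated sulfone adds to the enal and Smiles rearrangement with loss of SO2 and tetrazolate should give the E C7=C8 alkene in one flask; the C6 centre is beta to the carbanion and is not deprotonated, and the product has no carbonyl left to acidify C6–H.

**Compound list**

1 | 3,3-dimethylglutaric anhydride | O=C1CC(C)(C)CC(=O)O1 | starting material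
2 | 5-methoxy-3,3-dimethyl-5-oxopentanoic acid | COC(=O)CC(C)(C)CC(=O)O | intermediate
3 | bis(trimethylsilyl)acetylene | C[Si](C)(C)C#C[Si](C)(C)C | starting material
4 | methyl 5-chloro-3,3-dimethyl-5-oxopentanoate | COC(=O)CC(C)(C)CC(=O)Cl | intermediate
5 | methyl 3,3-dimethyl-5-oxo-7-(trimethylsilyl)hept-6-ynoate | COC(=O)CC(C)(C)CC(=O)C#C[Si](C)(C)C | intermediate
6 | methyl (5R)-5-hydroxy-3,3-dimethyl-7-(trimethylsilyl)hept-6-ynoate | C[Si](C)(C)C#C[C@H](O)CC(C)(C)CC(=O)OC | intermediate
7 | methyl (5R)-5-hydroxy-3,3-dimethylhept-6-ynoate | C#C[C@H](O)CC(C)(C)CC(=O)OC | intermediate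
8 | paraformaldehyde (formaldehyde source) | C=O | starting material
9 | methyl (5R)-8-(dicyclohexylamino)-5-hydroxy-3,3-dimethyloct-6-ynoate | C1CCCCC1N(C1CCCCC1)CC#C[C@H](O)CC(C)(C)CC(=O)OC | intermediate
10 | methyl (5R)-5-hydroxy-3,3-dimethylocta-6,7-dienoate | C=C=C[C@H](O)CC(C)(C)CC(=O)OC | intermediate
11 | (6R)-4,4-dimethyl-6-(propa-1,2-dien-1-yl)oxan-2-one | C=C=C[C@H]1CC(C)(C)CC(=O)O1 | intermediate
12 | tert-butyl{[(2R)-4,4-dimethyl-2-(propa-1,2-dien-1-yl)-3,4-dihydro-2H-pyran-6-yl]oxy}dimethylsilane | C=C=C[C@H]1CC(C)(C)C=C(O[Si](C)(C)C(C)(C)C)O1 | intermediate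
13 | tert-butyldimethylsilyl (1S)-6,6-dimethyl-2-methylidenecyclohex-3-ene-1-carboxylate | C=C1C=CCC(C)(C)[C@@H]1C(=O)O[Si](C)(C)C(C)(C)C | intermediate
14 | (1S)-6,6-dimethyl-2-methylidenecyclohex-3-ene-1-carboxylic acid | C=C1C=CCC(C)(C)[C@@H]1C(=O)O | intermediate
15 | [(1S)-6,6-dimethyl-2-methylidenecyclohex-3-en-1-yl]methanol | C=C1C=CCC(C)(C)[C@@H]1CO | intermediate
16 | 5-({[(1S)-6,6-dimethyl-2-methylidenecyclohex-3-en-1-yl]methyl}sulfanyl)-1-phenyl-1H-tetrazole | C=C1C=CCC(C)(C)[C@@H]1CSc2nnnn2-c3ccccc3 | intermediate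
17 | 5-({[(1S)-6,6-dimethyl-2-methylidenecyclohex-3-en-1-yl]methyl}sulfinyl)-1-phenyl-1H-tetrazole (both sulfur epimers) | C=C1C=CCC(C)(C)[C@@H]1CS(=O)c2nnnn2-c3ccccc3 | intermediate
18 | 5-({[(1S)-6,6-dimethyl-2-methylidenecyclohex-3-en-1-yl]methyl}sulfonyl)-1-phenyl-1H-tetrazole | C=C1C=CCC(C)(C)[C@@H]1CS(=O)(=O)c2nnnn2-c3ccccc3 | intermediate
19 | 1,2,3-trimethylbenzene | Cc1cccc(C)c1C | starting material
20 | 1-(bromomethyl)-2,3,4-trimethylbenzene | Cc1ccc(CBr)c(C)c1C | intermediate
21 | diethyl [(2,3,4-trimethylphenyl)methyl]phosphonate | CCOP(=O)(Cc1ccc(C)c(C)c1C)OCC | intermediate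
22 | crocetin dialdehyde, (2E,4E,6E,8E,10E,12E,14E)-2,6,11,15-tetramethylhexadeca-2,4,6,8,10,12,14-heptaenedial | O=C/C(C)=C/C=C/C(C)=C/C=C/C=C(C)/C=C/C=C(C)/C=O | starting material
23 | (2E,4E,6E,8E,10E,12E,14E,16E)-2,6,11,15-tetramethyl-17-(2,3,4-trimethylphenyl)heptadeca-2,4,6,8,10,12,14,16-octaenal | O=C/C(C)=C/C=C/C(C)=C/C=C/C=C(C)/C=C/C=C(C)/C=C/c1ccc(C)c(C)c1C | intermediate
24 | (6S)-3,4-didehydro-γ,χ-carotene, 1-{(1E,3E,5E,7E,9E,11E,13E,15E,17E)-18-[(1S)-6,6-dimethyl-2-methylidenecyclohex-3-en-1-yl]-3,7,12,16-tetramethyloctadeca-1,3,5,7,9,11,13,15,17-nonaen-1-yl}-2,3,4-trimethylbenzene | C=C1C=CCC(C)(C)[C@@H]1/C=C/C(C)=C/C=C/C(C)=C/C=C/C=C(C)/C=C/C=C(C)/C=C/c1ccc(C)c(C)c1C | target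

**Step count and risks**

Total: 13 steps. Longest linear sequence: 10 steps (steps 1 to 9, then 13).

Step 6 (Proposed new method). The boat transition state may be reached too slowly, so that C-silylation, hydrolysis of the ketene acetal or thermal oligomerisation of the allene take over. The fallback uses known chemistry, sets out from 7 and comes back at 14. It keeps the ring-closing Claisen event but replaces the allene by an E-alkene, the substrate class for which the lactone-enolate Claisen carbocyclisation is established, and makes the methylidene afterwards by sulfoxide elimination.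
- Semi-hydrogenation of 7 (H2, Pd/CaCO3 poisoned with Pb(OAc)2, quinoline) gives methyl (5R)-5-hydroxy-3,3-dimethylhept-6-enoate F1, which is lactonised (camphorsulfonic acid) to (6R)-6-ethenyl-4,4-dimethyloxan-2-one F2.
- Cross-metathesis with allyl phenyl sulfide (second-generation Hoveyda–Grubbs catalyst) gives (6R)-4,4-dimethyl-6-[(1E)-3-(phenylsulfanyl)prop-1-en-1-yl]oxan-2-one F3.
- Enolisation and silylation as in step 6 give tert-butyl({(2R)-4,4-dimethyl-2-[(1E)-3-(phenylsulfanyl)prop-1-en-1-yl]-3,4-dihydro-2H-pyran-6-yl}oxy)dimethylsilane F4. In hot toluene it should rearrange through the same boat to tert-butyldimethylsilyl (1R,2R)-6,6-dimethyl-2-[(phenylsulfanyl)methyl]cyclohex-3-ene-1-carboxylate F5. Hydrolysis gives (1R,2R)-6,6-dimethyl-2-[(phenylsulfanyl)methyl]cyclohex-3-ene-1-carboxylic acid F6. The sense of transfer to C6 is the same as in step 6; the descriptor changes only because C5 is now sp3.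
- NaIO4 gives (1R,2R)-6,6-dimethyl-2-[(phenylsulfinyl)methyl]cyclohex-3-ene-1-carboxylic acid F7 (both sulfur epimers). Thermal syn-elimination (toluene, 100 °C), which has only the C5–H to take, gives 14.

Step 13. E-selectivity at C7=C8 may be incomplete, or the sulfonyl carbanion may take a proton from the polyenal instead of adding to it. The fallback reverses the polarity to a Horner–Wadsworth–Emmons reaction, sets out from 15 and 23 and comes back at 24.
- 15 is oxidised (Dess–Martin periodinane, NaHCO3, CH2Cl2, 0 °C) to (1S)-6,6-dimethyl-2-methylidenecyclohex-3-ene-1-carbaldehyde F8, which is used at once.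
- 23 is reduced (NaBH4, MeOH/THF) to (2E,4E,6E,8E,10E,12E,14E,16E)-2,6,11,15-tetramethyl-17-(2,3,4-trimethylphenyl)heptadeca-2,4,6,8,10,12,14,16-octaen-1-ol F9. ZnI2 and P(OEt)3 convert it into diethyl [(2E,4E,6E,8E,10E,12E,14E,16E)-2,6,11,15-tetramethyl-17-(2,3,4-trimethylphenyl)heptadeca-2,4,6,8,10,12,14,16-octaen-1-yl]phosphonate F10.
- The preformed anion of F10 (NaN(SiMe3)2, THF, −78 °C) is treated with F8 and should give 24 with the E-preference of allylic phosphonates. Adding the aldehyde cold to the weakly basic polyenyl anion limits enolisation at C6.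

Step 10. Attack at position 5 and a second bromomethylation may give isomers that are hard to separate. The fallback sets out from 19 and comes back at 20. Rieche formylation (Cl2CHOCH3, TiCl4, CH2Cl2, 0 °C) stops after one substitution because the product is deactivated. It goes through 1-[chloro(methoxy)methyl]-2,3,4-trimethylbenzene F11, which is hydrolysed on work-up to 2,3,4-trimethylbenzaldehyde F12. NaBH4 gives (2,3,4-trimethylphenyl)methanol F13, and PBr3 (Et2O, 0 °C) gives 20.

Further compounds
F1 | step 6 | methyl (5R)-5-hydroxy-3,3-dimethylhept-6-enoate | C=C[C@H](O)CC(C)(C)CC(=O)OC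
F2 | step 6 | (6R)-6-ethenyl-4,4-dimethyloxan-2-one | C=C[C@H]1CC(C)(C)CC(=O)O1
F3 | step 6 | (6R)-4,4-dimethyl-6-[(1E)-3-(phenylsulfanyl)prop-1-en-1-yl]oxan-2-one | c1ccccc1SC/C=C/[C@H]1CC(C)(C)CC(=O)O1
F4 | step 6 | tert-butyl({(2R)-4,4-dimethyl-2-[(1E)-3-(phenylsulfanyl)prop-1-en-1-yl]-3,4-dihydro-2H-pyran-6-yl}oxy)dimethylsilane | c1ccccc1SC/C=C/[C@H]1CC(C)(C)C=C(O[Si](C)(C)C(C)(C)C)O1
F5 | step 6 | tert-butyldimethylsilyl (1R,2R)-6,6-dimethyl-2-[(phenylsulfanyl)methyl]cyclohex-3-ene-1-carboxylate | c1ccccc1SC[C@@H]1C=CCC(C)(C)[C@@H]1C(=O)O[Si](C)(C)C(C)(C)C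
F6 | step 6 | (1R,2R)-6,6-dimethyl-2-[(phenylsulfanyl)methyl]cyclohex-3-ene-1-carboxylic acid | c1ccccc1SC[C@@H]1C=CCC(C)(C)[C@@H]1C(=O)O
F7 | step 6 | (1R,2R)-6,6-dimethyl-2-[(phenylsulfinyl)methyl]cyclohex-3-ene-1-carboxylic acid (both sulfur epimers) | O=S(c1ccccc1)C[C@@H]1C=CCC(C)(C)[C@@H]1C(=O)O
F8 | step 13 | (1S)-6,6-dimethyl-2-methylidenecyclohex-3-ene-1-carbaldehyde | C=C1C=CCC(C)(C)[C@@H]1C=O
F9 | step 13 | (2E,4E,6E,8E,10E,12E,14E,16E)-2,6,11,15-tetramethyl-17-(2,3,4-trimethylphenyl)heptadeca-2,4,6,8,10,12,14,16-octaen-1-ol | OC/C(C)=C/C=C/C(C)=C/C=C/C=C(C)/C=C/C=C(C)/C=C/c1ccc(C)c(C)c1C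
F10 | step 13 | diethyl [(2E,4E,6E,8E,10E,12E,14E,16E)-2,6,11,15-tetramethyl-17-(2,3,4-trimethylphenyl)heptadeca-2,4,6,8,10,12,14,16-octaen-1-yl]phosphonate | CCOP(=O)(OCC)C/C(C)=C/C=C/C(C)=C/C=C/C=C(C)/C=C/C=C(C)/C=C/c1ccc(C)c(C)c1C
F11 | step 10 | 1-[chloro(methoxy)methyl]-2,3,4-trimethylbenzene | COC(Cl)c1ccc(C)c(C)c1C
F12 | step 10 | 2,3,4-trimethylbenzaldehyde | O=Cc1ccc(C)c(C)c1C
F13 | step 10 | (2,3,4-trimethylphenyl)methanol | OCc1ccc(C)c(C)c1C
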